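**Retrosynthetic overview**

1. Endgame: the free acid comes from its tert-butyl ester, the ring A C3 chlorine from an ortho-directed chlorination, and the 4-O-methyl group from alkylation of the single free phenol. This leads back to the unchlorinated, unmethylated depside tert-butyl ester.
2. Key disconnection: ring A is opened between C1 and C6 (retro-aldol). The strategy rests on ring A plus the depside carbonyl being a butyryl-primed tetraketide: the ester C=O is chain C1, ring A C1 is chain C2, the oxygens on ring A C2 and C4 are the chain C3 and C5 ketones, and ring A C6 with its propyl group is chain C7–C10. The open chain can therefore already sit as the ester on the ring B C4 oxygen.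
3. The aryl 3,5,7-trioxodecanoate comes from an acylketene (thermolysis of a 6-(2,4-dioxoheptyl)dioxinone) captured by the non-chelated 4-OH of tert-butyl 2,4-dihydroxy-6-propylbenzoate.
4. The dioxinone arm is 2,2,6-trimethyl-1,3-dioxin-4-one acylated twice (acetyl, then butanoyl). The ring B arm is 5-propylresorcinol, carboxylated and then tert-butylated.
5. Ring order: ring B is bought as an arene; ring A is the only ring made, in step 6, on the finished ester linkage.

Key step: step 6

Remark: the target has no stereocentre. The only stereogenic carbon on the route belongs to the transient racemic aldol adduct of the key step and is removed in the same flask.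

**Route**

Step 1
Reactants: 1 2,2,6-trimethyl-4H-1,3-dioxin-4-one; 2 acetyl chloride
Product: 3 2,2-dimethyl-6-(2-oxopropyl)-4H-1,3-dioxin-4-one
Conditions: 1 (2 equiv), LiN(SiMe3)2 (2 equiv), THF, −78 °C; then 2 (1 equiv), −78 °C; aq NH4Cl
Reagents that add atoms: none
Why: Kinetic γ-deprotonation gives the lithium dienolate of the vinylogous ester, which undergoes Claisen-type C-acylation at the 6-methyl carbon, the second equivalent of dienolate taking up the proton of the more acidic β-keto product.

Step 2
Reactants: 3 2,2-dimethyl-6-(2-oxopropyl)-4H-1,3-dioxin-4-one; 4 butanoyl chloride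
Product: 5 6-(2,4-dioxoheptyl)-2,2-dimethyl-4H-1,3-dioxin-4-one
Conditions: LiN(i-Pr)2 (2.2 equiv per 3), THF, −78 °C; then 4 (0.5 equiv per 3), −78 °C; 1 M aq HCl to pH 3
Reagents that add atoms: none
Why: Double deprotonation gives a dianion whose terminal, last-formed methyl carbanion is acylated in a dianion Claisen condensation, the acid chloride being kept limiting because the tricarbonyl product consumes base.

Step 3
Reactants: 6 5-propylresorcinol
Product: 7 2,4-dihydroxy-6-propylbenzoic acid
Conditions: MeOMgOCO2Me (2 M in DMF, 4 equiv), 120 °C, N2; then cold 2 M aq HCl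
Reagents that add atoms: magnesium methyl carbonate, COC(=O)O[Mg]OC
Why: In this chelation-controlled Kolbe–Schmitt-type carboxylation the magnesium phenoxide delivers CO2 ortho to one hydroxyl and para to the other (C4 and C6 of the symmetric resorcinol are equivalent), and the magnesium salicylate chelate holds the carboxyl until cold acidification.

Step 4
Reactants: 7 2,4-dihydroxy-6-propylbenzoic acid
Product: 8 tert-butyl 2,4-dihydroxy-6-propylbenzoate
Conditions: O-tert-butyl-N,N'-diisopropylisourea (2 equiv), CH2Cl2, rt
Reagents that add atoms: O-tert-butyl-N,N'-diisopropylisourea, CC(C)N=C(NC(C)C)OC(C)(C)C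
Why: Isourea esterification transfers tert-butyl to the carboxylate oxygen through an ion pair, so the doubly ortho-substituted carboxyl is no steric obstacle, the less acidic phenols should not react, and room temperature avoids decarboxylation.

Step 5
Reactants: 5 6-(2,4-dioxoheptyl)-2,2-dimethyl-4H-1,3-dioxin-4-one; 8 tert-butyl 2,4-dihydroxy-6-propylbenzoate
Product: 10 tert-butyl 2-hydroxy-6-propyl-4-(3,5,7-trioxodecanoyloxy)benzoate, via acylketene dec-1-ene-1,3,5,7-tetraone 9 (not isolated)
Conditions: 8 (2 equiv), PhMe, 110 °C, N2 sweep; evaporate, crude 10 used directly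
Reagents that add atoms: none
Why: Thermal retro-hetero-Diels–Alder loss of acetone gives acylketene 9, which is captured under neutral conditions by the free 4-OH of 8 (the 2-OH is held in a hydrogen bond to the ester carbonyl), excess phenol suppressing cyclisation of the ketene onto its own enol oxygen.

Step 6
Reactants: 10 tert-butyl 2-hydroxy-6-propyl-4-(3,5,7-trioxodecanoyloxy)benzoate
Product: 12 tert-butyl 4-(2,4-dihydroxy-6-propylbenzoyloxy)-2-hydroxy-6-propylbenzoate, via cyclic aldol adduct 11 (not isolated)
Conditions: Et3N (3 equiv), CH2Cl2, 0 °C to rt; then 1 M aq HCl, rt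
Reagents that add atoms: none
Why: Et3N enolises the chain and the C2 carbon of the β-keto ester, activated by both the ester and the C3 ketone, adds to the C7 ketone to form the bond that becomes ring A C1–C6; the tertiary aldol 11 then loses water on acidification and the cyclohexenedione tautomerises irreversibly to the resorcinol ring. The closest known reaction type is the biomimetic aldol–aromatisation of 3,5,7-triketo esters, made by acylketene capture, to β-resorcylate esters. Ring A closes in a six-membered exo-trig aldol of a stabilised enolate (enolexo with respect to the ester enolate), a favoured mode. The stereocentre created at chain C7 is racemic and is erased by the dehydration, so none has to be controlled. The step needs the C2-to-C7 aldol to win over C6-to-C1 Claisen closure, lactonisation to a 2-pyranone and base-induced elimination of the ring B aryloxide; a weak amine base in an aprotic, nucleophile-free medium at low temperature should form only the mono-enolate, which does not attack or fragment the ester, and aromatisation pulls the aldol forward.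

Step 7
Reactants: 12 tert-butyl 4-(2,4-dihydroxy-6-propylbenzoyloxy)-2-hydroxy-6-propylbenzoate
Product: 13 tert-butyl 2-hydroxy-4-(2-hydroxy-4-methoxy-6-propylbenzoyloxy)-6-propylbenzoate
Conditions: MeI (1.1 equiv), K2CO3 (1.1 equiv), acetone, rt
Reagents that add atoms: iodomethane, CI
Why: Williamson etherification with one equivalent of weak base should alkylate only the ring A 4-OH, the most acidic phenol and the only one of the three not hydrogen-bonded to an ortho ester carbonyl.

Step 8
Reactants: 13 tert-butyl 2-hydroxy-4-(2-hydroxy-4-methoxy-6-propylbenzoyloxy)-6-propylbenzoate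
Product: 14 tert-butyl 4-(3-chloro-2-hydroxy-4-methoxy-6-propylbenzoyloxy)-2-hydroxy-6-propylbenzoate
Conditions: SO2Cl2 (1.05 equiv), 2,2,6,6-tetramethylpiperidine (10 mol %), PhMe, 0 °C to rt
Reagents that add atoms: sulfuryl chloride, O=S(=O)(Cl)Cl
Why: In this amine-catalysed ortho-selective electrophilic chlorination of a phenol, the hindered N-chloroamine formed in situ is held by hydrogen bonding to the ring A 2-OH and delivers chlorine to its only free ortho carbon, C3 (C5 is para), while ring B, whose 4-oxygen is acylated, is much less electron-rich and should not react with one equivalent.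

Step 9
Reactants: 14 tert-butyl 4-(3-chloro-2-hydroxy-4-methoxy-6-propylbenzoyloxy)-2-hydroxy-6-propylbenzoate
Product: 15 3-chlorodivaricatic acid, 4-(3-chloro-2-hydroxy-4-methoxy-6-propylbenzoyloxy)-2-hydroxy-6-propylbenzoic acid
Conditions: CF3CO2H/CH2Cl2 (1:4), 0 °C to rt
Reagents that add atoms: none
Why: Acidolysis of the tert-butyl ester by alkyl–oxygen cleavage through the tert-butyl cation (lost as 2-methylpropene) needs no nucleophile, so the depside aryl ester, the methyl ether and the aryl chloride should survive.

**Compound list**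

1 | 2,2,6-trimethyl-4H-1,3-dioxin-4-one | CC1=CC(=O)OC(C)(C)O1 | starting material
2 | acetyl chloride | CC(=O)Cl | starting material
3 | 2,2-dimethyl-6-(2-oxopropyl)-4H-1,3-dioxin-4-one | CC(=O)CC1=CC(=O)OC(C)(C)O1 | intermediate
4 | butanoyl chloride | CCCC(=O)Cl | starting material
5 | 6-(2,4-dioxoheptyl)-2,2-dimethyl-4H-1,3-dioxin-4-one | CCCC(=O)CC(=O)CC1=CC(=O)OC(C)(C)O1 | intermediate
6 | 5-propylresorcinol (5-propylbenzene-1,3-diol) | CCCc1cc(O)cc(O)c1 | starting material
7 | 2,4-dihydroxy-6-propylbenzoic acid | CCCc1cc(O)cc(O)c1C(=O)O | intermediate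
8 | tert-butyl 2,4-dihydroxy-6-propylbenzoate | CCCc1cc(O)cc(O)c1C(=O)OC(C)(C)C | intermediate
9 | dec-1-ene-1,3,5,7-tetraone (acylketene) | CCCC(=O)CC(=O)CC(=O)C=C=O | intermediate
10 | tert-butyl 2-hydroxy-6-propyl-4-(3,5,7-trioxodecanoyloxy)benzoate | CCCC(=O)CC(=O)CC(=O)CC(=O)Oc1cc(CCC)c(C(=O)OC(C)(C)C)c(O)c1 | intermediate
11 | tert-butyl 4-[(2,6-dihydroxy-4-oxo-6-propylcyclohex-1-ene-1-carbonyl)oxy]-2-hydroxy-6-propylbenzoate (racemic cyclic aldol adduct) | CCCC1(O)CC(=O)CC(O)=C1C(=O)Oc1cc(CCC)c(C(=O)OC(C)(C)C)c(O)c1 | intermediate
12 | tert-butyl 4-(2,4-dihydroxy-6-propylbenzoyloxy)-2-hydroxy-6-propylbenzoate | CCCc1cc(O)cc(O)c1C(=O)Oc1cc(CCC)c(C(=O)OC(C)(C)C)c(O)c1 | intermediate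
13 | tert-butyl 2-hydroxy-4-(2-hydroxy-4-methoxy-6-propylbenzoyloxy)-6-propylbenzoate | CCCc1cc(OC)cc(O)c1C(=O)Oc1cc(CCC)c(C(=O)OC(C)(C)C)c(O)c1 | intermediate
14 | tert-butyl 4-(3-chloro-2-hydroxy-4-methoxy-6-propylbenzoyloxy)-2-hydroxy-6-propylbenzoate | CCCc1cc(OC)c(Cl)c(O)c1C(=O)Oc1cc(CCC)c(C(=O)OC(C)(C)C)c(O)c1 | intermediate
15 | 3-chlorodivaricatic acid | CCCc1cc(OC(=O)c2c(CCC)cc(OC)c(Cl)c2O)cc(O)c1C(=O)O | target

**Step count**

Total steps: 9. Longest linear sequence: 7 steps (steps 1, 2, 5, 6, 7, 8, 9, or equally steps 3, 4, 5, 6, 7, 8, 9).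

**Steps most likely to fail**

Step 8. What may go wrong: loss of ortho direction. The ring A 2-OH is tied up in a hydrogen bond to the depside carbonyl and may not engage the N-chloroamine, so chlorine could enter para to it (C5) or twice. The fallback sets out from 13 and returns at 14, using bromine as a removable blocking group. N-Bromosuccinimide in MeCN at 0 °C should brominate ring A para to the 2-OH and give tert-butyl 4-(5-bromo-2-hydroxy-4-methoxy-6-propylbenzoyloxy)-2-hydroxy-6-propylbenzoate F1. SO2Cl2 in CH2Cl2 at 0 °C then finds C3 as the only open position of ring A and should give tert-butyl 4-(5-bromo-3-chloro-2-hydroxy-4-methoxy-6-propylbenzoyloxy)-2-hydroxy-6-propylbenzoate F2. Bu3SnH with azobisisobutyronitrile in PhMe at 80 °C should cleave the C–Br bond by a radical chain and leave the C–Cl bond, which gives 14.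

Step 6. What may go wrong: departure of the ring B aryloxide from the enolised chain (elimination to the acylketene, Claisen closure of C6 on C1, or lactonisation to a 2-pyranone) faster than the aldol closure. The fallback sets out from 5 and returns at 13: the same aldol–aromatisation is run on the dioxinone, where the carboxyl is locked in the acetal ring and carries no leaving group. Et3N in CH2Cl2 at rt should convert 5 into 7-hydroxy-2,2-dimethyl-5-propyl-4H-1,3-benzodioxin-4-one F3. MeI and K2CO3 in acetone should give 7-methoxy-2,2-dimethyl-5-propyl-4H-1,3-benzodioxin-4-one F4. KOH in aqueous dioxane, then cold acid, should open the acetal to 2-hydroxy-4-methoxy-6-propylbenzoic acid F5. N,N'-Dicyclohexylcarbodiimide in toluene should then esterify F5 with the free 4-OH of 8 to give 13.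

Step 5. What may go wrong: consumption of the acylketene by its own C5 enol oxygen (cyclisation to a 2-pyranone), or double acylation, before the ester-deactivated 4-OH of 8 adds. The fallback sets out from 7 and returns at 12: ring A is taken from acid 7 and joined by carbodiimide esterification instead of ketene capture. Benzyl bromide (2.2 equiv) and K2CO3 in DMF should give benzyl 4-(benzyloxy)-2-hydroxy-6-propylbenzoate F6. KOH in aqueous DMSO should saponify it to 4-(benzyloxy)-2-hydroxy-6-propylbenzoic acid F7. N,N'-Dicyclohexylcarbodiimide in toluene with 8 should give tert-butyl 4-[4-(benzyloxy)-2-hydroxy-6-propylbenzoyloxy]-2-hydroxy-6-propylbenzoate F8. Hydrogenolysis (H2, Pd/C, EtOAc) of the benzyl ether should then give 12.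

**Further compounds**

F1 | step 8 | tert-butyl 4-(5-bromo-2-hydroxy-4-methoxy-6-propylbenzoyloxy)-2-hydroxy-6-propylbenzoate | CCCc1c(Br)c(OC)cc(O)c1C(=O)Oc1cc(CCC)c(C(=O)OC(C)(C)C)c(O)c1
F2 | step 8 | tert-butyl 4-(5-bromo-3-chloro-2-hydroxy-4-methoxy-6-propylbenzoyloxy)-2-hydroxy-6-propylbenzoate | CCCc1c(Br)c(OC)c(Cl)c(O)c1C(=O)Oc1cc(CCC)c(C(=O)OC(C)(C)C)c(O)c1
F3 | step 6 | 7-hydroxy-2,2-dimethyl-5-propyl-4H-1,3-benzodioxin-4-one | CCCc1cc(O)cc2OC(C)(C)OC(=O)c12
F4 | step 6 | 7-methoxy-2,2-dimethyl-5-propyl-4H-1,3-benzodioxin-4-one | CCCc1cc(OC)cc2OC(C)(C)OC(=O)c12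
F5 | step 6 | 2-hydroxy-4-methoxy-6-propylbenzoic acid | CCCc1cc(OC)cc(O)c1C(=O)O
F6 | step 5 | benzyl 4-(benzyloxy)-2-hydroxy-6-propylbenzoate | CCCc1cc(OCc2ccccc2)cc(O)c1C(=O)OCc1ccccc1
F7 | step 5 | 4-(benzyloxy)-2-hydroxy-6-propylbenzoic acid | CCCc1cc(OCc2ccccc2)cc(O)c1C(=O)O
F8 | step 5 | tert-butyl 4-[4-(benzyloxy)-2-hydroxy-6-propylbenzoyloxy]-2-hydroxy-6-propylbenzoate | CCCc1cc(OCc2ccccc2)cc(O)c1C(=O)Oc1cc(CCC)c(C(=O)OC(C)(C)C)c(O)c1
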